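**Retrosynthetic overview**
1. Ten-membered ring (formed last): cut C1–C10 to give the (Z)-alkenyl iodide/aldehyde 26, closed by an intramolecular Ni/Cr (Nozaki–Hiyama–Kishi) addition that also sets C1.
2. Butenolide (formed second): cut C11–C12, C12–O6 and C13–O to give the open-chain 2-substituted 2,3-allenol 20 plus CO, by Pd(II)/CuCl2 chlorocyclocarbonylation followed by Cl→OAc exchange.
3. Enabling feature: in the 13-oxygenated 7(11)-en-12,6-olide, the atoms C13–C11(=C7)–C12 next to the C6–O bond are the retron of a 1,1-disubstituted allene C7=C11=C13H2 beside a C6 carbinol. The central carbon C11 receives the carbonyl, the terminus C13 the heteroatom, and C7=C11 becomes the ring alkene.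
4. Allenol: cut C6–C7 to give epoxy aldehyde 6 (C1–C6, oxirane from Sharpless epoxidation, first ring) and propargylic bromide 16 (C7–C14, C8 from Zn-ProPhenol alkynylation), joined by indium SE2′ allenylation; C6 is corrected by Mitsunobu inversion.
5. Order of ring formation: oxirane (step 3), butenolide (step 15), ten-membered ring (step 19).

Key step: step 15

Remark: the ester is read from the SMILES as the (E)-2-methylbut-2-enoate (tiglate, Tig) and the ring alkene C9=C10 as Z. Germacrane numbering of the target (C1–C10 ring, C11 lactone α-carbon, C12 carbonyl, C13 CH2O, C14 methyl on C10, C15 methyl on C4) is used for all intermediates. TBS = tert-butyldimethylsilyl.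

Step 1
Reactants: 1 pent-4-yn-1-ol
Product: 2 tert-butyldimethyl(pent-4-yn-1-yloxy)silane
Conditions: TBSCl, imidazole, DMF, rt
Reagents that add atoms: tert-butyldimethylsilyl chloride, CC(C)(C)[Si](C)(C)Cl
Why: Routine silylation of the primary alcohol gives a C1–O protecting group that survives the organoaluminium, titanium, indium, Mitsunobu and palladium steps and is removed by fluoride near the end.

Step 2
Reactants: 2 tert-butyldimethyl(pent-4-yn-1-yloxy)silane
Product: 4 (E)-6-(tert-butyldimethylsilyloxy)-3-methylhex-2-en-1-ol, via alkenyldimethylalane 3 (not isolated)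
Conditions: Me3Al, Cp2ZrCl2 (cat.), CH2Cl2, 0 °C to rt; then (CH2O)n, THF, rt
Reagents that add atoms: trimethylaluminium, C[Al](C)C; formaldehyde (from paraformaldehyde), C=O
Why: Negishi zirconium-catalysed syn-carboalumination adds methyl (C15) to the internal and aluminium to the terminal alkyne carbon, and the alkenylalane is trapped by formaldehyde with retention, which gives the E-trisubstituted allylic alcohol (C3 trans to C6).

Step 3
Reactants: 4 (E)-6-(tert-butyldimethylsilyloxy)-3-methylhex-2-en-1-ol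
Product: 5 [(2R,3R)-3-[3-(tert-butyldimethylsilyloxy)propyl]-3-methyloxiran-2-yl]methanol
Conditions: Ti(OiPr)4, D-(−)-diethyl tartrate, t-BuOOH, 4 Å MS, CH2Cl2, −20 °C
Reagents that add atoms: tert-butyl hydroperoxide, CC(C)(C)OO
Why: Sharpless asymmetric epoxidation under reagent control; D-(−)-tartrate delivers oxygen to the face of this geraniol-type E-allylic alcohol that gives the (2R,3R)-epoxy alcohol, i.e. C4 (R) and C5 (R) of the target.

Step 4
Reactants: 5 [(2R,3R)-3-[3-(tert-butyldimethylsilyloxy)propyl]-3-methyloxiran-2-yl]methanol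
Product: 6 (2S,3R)-3-[3-(tert-butyldimethylsilyloxy)propyl]-3-methyloxirane-2-carbaldehyde
Conditions: Dess–Martin periodinane, NaHCO3, CH2Cl2, 0 °C
Reagents that add atoms: none
Why: Buffered Dess–Martin oxidation of the primary epoxy alcohol gives the aldehyde without epimerisation at C5 or opening of the oxirane (the descriptor at C5 changes only because the priorities change).

Step 5
Reactants: 7 ethyl but-2-ynoate
Product: 8 ethyl (Z)-3-iodobut-2-enoate
Conditions: NaI, AcOH, 115 °C
Reagents that add atoms: sodium iodide, [Na+].[I-]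
Why: Conjugate addition of iodide to the ynoate and protonation in acetic acid is a known hydroiodination that gives the Z-β-iodo enoate (iodine cis to the ester).

Step 6
Reactants: 8 ethyl (Z)-3-iodobut-2-enoate
Product: 9 (Z)-3-iodobut-2-en-1-ol
Conditions: DIBAL-H, CH2Cl2, −78 °C
Reagents that add atoms: none
Why: DIBAL-H reduces the ester to the allylic alcohol at low temperature without touching the alkenyl iodide or the Z geometry.

Step 7
Reactants: 9 (Z)-3-iodobut-2-en-1-ol
Product: 10 (Z)-3-iodobut-2-enal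
Conditions: MnO2, CH2Cl2, rt
Reagents that add atoms: none
Why: MnO2 oxidises the allylic alcohol selectively to the enal under neutral conditions that keep the Z geometry; the aldehyde is used at once.

Step 8
Reactants: 10 (Z)-3-iodobut-2-enal; 11 tert-butyldimethyl(prop-2-yn-1-yloxy)silane
Product: 13 (4S,5Z)-1-(tert-butyldimethylsilyloxy)-6-iodohept-5-en-2-yn-4-ol, via alkynyl(methyl)zinc 12 (not isolated)
Conditions: (R,R)-ProPhenol (cat.), Me2Zn, Ph3PO (cat.), toluene, 4 °C
Reagents that add atoms: none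
Why: Zn-ProPhenol (Trost) asymmetric alkynylation of an α,β-unsaturated aldehyde, in which the dinuclear zinc catalyst from the (R,R)-ligand should deliver the zinc acetylide to the Re face of the enal and so set C8 as S under reagent control, 1,2-addition leaving the iodoalkene intact.

Step 9
Reactants: 13 (4S,5Z)-1-(tert-butyldimethylsilyloxy)-6-iodohept-5-en-2-yn-4-ol
Product: 14 (4S,5Z)-1-(tert-butyldimethylsilyloxy)-6-iodohept-5-en-2-yn-4-yl (E)-2-methylbut-2-enoate
Conditions: tiglic acid, DCC, DMAP (cat.), CH2Cl2, 0 °C to rt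
Reagents that add atoms: tiglic acid, C/C=C(\C)C(=O)O
Why: Steglich esterification puts the tiglate on C8 early, so that no protecting group is needed there, and avoids the base-induced deconjugation known for the acid chloride.

Step 10
Reactants: 14 (4S,5Z)-1-(tert-butyldimethylsilyloxy)-6-iodohept-5-en-2-yn-4-yl (E)-2-methylbut-2-enoate
Product: 15 (4S,5Z)-1-hydroxy-6-iodohept-5-en-2-yn-4-yl (E)-2-methylbut-2-enoate
Conditions: HF·pyridine, pyridine, THF, 0 °C
Reagents that add atoms: none
Why: Buffered HF·pyridine cleaves the primary propargylic silyl ether and leaves the ester and the alkenyl iodide alone.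

Step 11
Reactants: 15 (4S,5Z)-1-hydroxy-6-iodohept-5-en-2-yn-4-yl (E)-2-methylbut-2-enoate
Product: 16 (4S,5Z)-1-bromo-6-iodohept-5-en-2-yn-4-yl (E)-2-methylbut-2-enoate
Conditions: CBr4, PPh3, CH2Cl2, 0 °C
Reagents that add atoms: carbon tetrabromide, BrC(Br)(Br)Br
Why: Appel bromination converts the primary propargylic alcohol into the bromide by SN2 under neutral conditions.

Step 12
Reactants: 6 (2S,3R)-3-[3-(tert-butyldimethylsilyloxy)propyl]-3-methyloxirane-2-carbaldehyde; 16 (4S,5Z)-1-bromo-6-iodohept-5-en-2-yn-4-yl (E)-2-methylbut-2-enoate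
Product: 18 (1R)-1-[(2R,3R)-3-[3-(tert-butyldimethylsilyloxy)propyl]-3-methyloxiran-2-yl]-2-[(1S,2Z)-3-iodo-1-[(E)-2-methylbut-2-enoyloxy]but-2-en-1-yl]buta-2,3-dien-1-ol (6R-allenol), via propargylindium dibromide 17 (not isolated)
Conditions: In powder, THF/H2O (1:1), rt
Reagents that add atoms: none
Why: Indium inserts into the propargylic C–Br bond and the propargylindium adds to the aldehyde through a six-membered SE2′ transition state, which for γ-substituted propargyl bromides gives the 2-substituted 2,3-allenol (Barbier allenylation) and forms C6–C7; the polar Cornforth model for the α,β-epoxy aldehyde predicts the 6R (anti) carbinol as the main epimer, and any 6S epimer formed is compound 20 itself and is added after step 14.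

Step 13
Reactants: 18 6R-allenol
Product: 19 (1S)-1-[(2R,3R)-3-[3-(tert-butyldimethylsilyloxy)propyl]-3-methyloxiran-2-yl]-2-[(1S,2Z)-3-iodo-1-[(E)-2-methylbut-2-enoyloxy]but-2-en-1-yl]buta-2,3-dien-1-yl chloroacetate
Conditions: ClCH2CO2H, PPh3, DIAD, toluene, 0 °C to rt
Reagents that add atoms: chloroacetic acid, OC(=O)CCl
Why: Mitsunobu esterification displaces the oxyphosphonium at C6 by chloroacetate in an SN2 step with inversion, which turns the Cornforth adduct into the 6S ester (the classical erythro-to-threo correction of epoxy alcohols).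

Step 14
Reactants: 19 6S-chloroacetate
Product: 20 (1S)-1-[(2R,3R)-3-[3-(tert-butyldimethylsilyloxy)propyl]-3-methyloxiran-2-yl]-2-[(1S,2Z)-3-iodo-1-[(E)-2-methylbut-2-enoyloxy]but-2-en-1-yl]buta-2,3-dien-1-ol (6S-allenol)
Conditions: K2CO3 (cat.), MeOH, 0 °C
Reagents that add atoms: none
Why: The chloroacetate is methanolysed far faster than the hindered, conjugated tiglate, so catalytic carbonate in cold methanol frees the C6 hydroxyl only.

Step 15
Reactants: 20 6S-allenol
Product: 23 (5S)-3-(chloromethyl)-5-[(2R,3R)-3-[3-(tert-butyldimethylsilyloxy)propyl]-3-methyloxiran-2-yl]-4-[(1S,2Z)-3-iodo-1-[(E)-2-methylbut-2-enoyloxy]but-2-en-1-yl]furan-2(5H)-one, via alkoxycarbonylpalladium chloride 21 (not isolated), via allylpalladium chloride 22 (not isolated)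
Conditions: PdCl2 (cat.), CuCl2 (excess), CO (1 atm), MgO, THF, rt
Reagents that add atoms: carbon monoxide, [C-]#[O+]; copper(II) chloride, Cl[Cu]Cl
Why: PdCl2, CO and the C6 hydroxyl give the alkoxycarbonylpalladium chloride 21, whose acyl carbon C12 adds to the central allene carbon C11 and so forms the C11–C12 bond and closes the lactone in a 5-exo insertion into the C11=C13 π bond (ring atoms O, C12, C11, C7, C6). The resulting 2-(alkoxycarbonyl)allylpalladium 22 is cleaved by CuCl2 at the unsubstituted terminus C13, which leaves the tetrasubstituted C7=C11 double bond inside the lactone and returns Pd(II). The closest known reaction is the PdCl2/CuCl2 chlorocyclocarbonylation of 2,3-allenols to 3-chloromethyl-2(5H)-furanones (a Semmelhack-type alkoxycarbonylation that ends in chlorination of the allyl–Pd bond). No stereocentre is made; C6 keeps its configuration because its C–O bond is never broken, and the geometry of the new alkene is fixed by the ring. The step needs regioselectivity for the central allene carbon and for chloride delivery to C13 (secured by the five-membered closure and by the primary, unhindered terminus) and chemoselectivity towards the alkenyl iodide, the oxirane and the esters (secured by excess CuCl2 holding palladium at +2, by the single free hydroxyl and by MgO, which takes up the HCl).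

Step 16
Reactants: 23 chloromethyl butenolide
Product: 24 (5S)-3-(acetoxymethyl)-5-[(2R,3R)-3-[3-(tert-butyldimethylsilyloxy)propyl]-3-methyloxiran-2-yl]-4-[(1S,2Z)-3-iodo-1-[(E)-2-methylbut-2-enoyloxy]but-2-en-1-yl]furan-2(5H)-one
Conditions: KOAc, 18-crown-6 (cat.), MeCN, rt
Reagents that add atoms: potassium acetate, CC(=O)[O-].[K+]
Why: SN2 displacement of the primary allylic chloride by acetate installs the C13 acetate, SN2′ attack being blocked because it would have to form a bond at the fully substituted C7.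

Step 17
Reactants: 24 acetoxymethyl butenolide silyl ether
Product: 25 (5S)-3-(acetoxymethyl)-5-[(2R,3R)-3-(3-hydroxypropyl)-3-methyloxiran-2-yl]-4-[(1S,2Z)-3-iodo-1-[(E)-2-methylbut-2-enoyloxy]but-2-en-1-yl]furan-2(5H)-one
Conditions: HF·pyridine, pyridine, THF, 0 °C to rt
Reagents that add atoms: none
Why: Buffered HF·pyridine removes the primary TBS ether without opening the oxirane and avoids the basic fluoride sources that would deprotonate the butenolide at C6.

Step 18
Reactants: 25 primary alcohol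
Product: 26 (5S)-3-(acetoxymethyl)-4-[(1S,2Z)-3-iodo-1-[(E)-2-methylbut-2-enoyloxy]but-2-en-1-yl]-5-[(2R,3R)-3-methyl-3-(3-oxopropyl)oxiran-2-yl]furan-2(5H)-one
Conditions: Dess–Martin periodinane, NaHCO3, CH2Cl2, 0 °C
Reagents that add atoms: none
Why: Buffered Dess–Martin oxidation gives the C1 aldehyde under neutral conditions that leave the esters, the oxirane and the alkenyl iodide untouched.

Step 19
Reactants: 26 iodo aldehyde
Product: 28 (1S,4R,5R,6S,8S,9Z)-13-acetoxy-4,5-epoxy-1-hydroxy-8-tigloyloxygermacra-7(11),9-dien-12,6-olide (CNP0222387.1), via alkenylchromium dichloride 27 (not isolated)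
Conditions: CrCl2 (excess), NiCl2 (cat.), DMSO/THF, rt, high dilution (slow addition)
Reagents that add atoms: none
Why: Intramolecular Nozaki–Hiyama–Kishi reaction, in which Ni(0) inserts into the alkenyl C–I bond with retention of the Z geometry and transmetalation gives the alkenylchromium(III) species that adds to the C1 aldehyde to close the ten-membered ring; with H8 held in the alkene plane by A(1,3) strain and C2 forced onto the ring face, the chromium-bound oxygen should take the exo position on the face of the C8 oxygen, which corresponds to the 1S carbinol.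

**Compound list**
1 | pent-4-yn-1-ol | C#CCCCO | starting material
2 | tert-butyldimethyl(pent-4-yn-1-yloxy)silane | C#CCCCO[Si](C)(C)C(C)(C)C | intermediate
3 | (E)-[5-(tert-butyldimethylsilyloxy)-2-methylpent-1-en-1-yl]dimethylalane | C[Al](C)/C=C(\C)CCCO[Si](C)(C)C(C)(C)C | intermediate
4 | (E)-6-(tert-butyldimethylsilyloxy)-3-methylhex-2-en-1-ol | OC/C=C(\C)CCCO[Si](C)(C)C(C)(C)C | intermediate
5 | [(2R,3R)-3-[3-(tert-butyldimethylsilyloxy)propyl]-3-methyloxiran-2-yl]methanol | CC(C)(C)[Si](C)(C)OCCC[C@@]1(C)O[C@@H]1CO | intermediate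
6 | (2S,3R)-3-[3-(tert-butyldimethylsilyloxy)propyl]-3-methyloxirane-2-carbaldehyde | CC(C)(C)[Si](C)(C)OCCC[C@@]1(C)O[C@@H]1C=O | intermediate
7 | ethyl but-2-ynoate | CC#CC(=O)OCC | starting material
8 | ethyl (Z)-3-iodobut-2-enoate | CCOC(=O)/C=C(/C)I | intermediate
9 | (Z)-3-iodobut-2-en-1-ol | OC/C=C(/C)I | intermediate
10 | (Z)-3-iodobut-2-enal | O=C/C=C(/C)I | intermediate
11 | tert-butyldimethyl(prop-2-yn-1-yloxy)silane | C#CCO[Si](C)(C)C(C)(C)C | starting material
12 | [3-(tert-butyldimethylsilyloxy)prop-1-yn-1-yl](methyl)zinc | C[Zn]C#CCO[Si](C)(C)C(C)(C)C | intermediate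
13 | (4S,5Z)-1-(tert-butyldimethylsilyloxy)-6-iodohept-5-en-2-yn-4-ol | O[C@H](C#CCO[Si](C)(C)C(C)(C)C)/C=C(/C)I | intermediate
14 | (4S,5Z)-1-(tert-butyldimethylsilyloxy)-6-iodohept-5-en-2-yn-4-yl (E)-2-methylbut-2-enoate | C/C=C(\C)C(=O)O[C@H](C#CCO[Si](C)(C)C(C)(C)C)/C=C(/C)I | intermediate
15 | (4S,5Z)-1-hydroxy-6-iodohept-5-en-2-yn-4-yl (E)-2-methylbut-2-enoate | C/C=C(\C)C(=O)O[C@H](C#CCO)/C=C(/C)I | intermediate
16 | (4S,5Z)-1-bromo-6-iodohept-5-en-2-yn-4-yl (E)-2-methylbut-2-enoate | C/C=C(\C)C(=O)O[C@H](C#CCBr)/C=C(/C)I | intermediate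
17 | propargylindium dibromide from 16 (indium on C13 in place of bromine) | C/C=C(\C)C(=O)O[C@H](C#CC[In](Br)Br)/C=C(/C)I | intermediate
18 | 6R-allenol: (1R)-1-[(2R,3R)-3-[3-(tert-butyldimethylsilyloxy)propyl]-3-methyloxiran-2-yl]-2-[(1S,2Z)-3-iodo-1-[(E)-2-methylbut-2-enoyloxy]but-2-en-1-yl]buta-2,3-dien-1-ol | CC(C)(C)[Si](C)(C)OCCC[C@@]1(C)O[C@@H]1[C@H](O)C(=C=C)[C@@H](OC(=O)/C(C)=C/C)/C=C(/C)I | intermediate
19 | 6S-chloroacetate: (1S)-1-[(2R,3R)-3-[3-(tert-butyldimethylsilyloxy)propyl]-3-methyloxiran-2-yl]-2-[(1S,2Z)-3-iodo-1-[(E)-2-methylbut-2-enoyloxy]but-2-en-1-yl]buta-2,3-dien-1-yl chloroacetate | CC(C)(C)[Si](C)(C)OCCC[C@@]1(C)O[C@@H]1[C@@H](OC(=O)CCl)C(=C=C)[C@@H](OC(=O)/C(C)=C/C)/C=C(/C)I | intermediate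
20 | 6S-allenol: (1S)-1-[(2R,3R)-3-[3-(tert-butyldimethylsilyloxy)propyl]-3-methyloxiran-2-yl]-2-[(1S,2Z)-3-iodo-1-[(E)-2-methylbut-2-enoyloxy]but-2-en-1-yl]buta-2,3-dien-1-ol | CC(C)(C)[Si](C)(C)OCCC[C@@]1(C)O[C@@H]1[C@@H](O)C(=C=C)[C@@H](OC(=O)/C(C)=C/C)/C=C(/C)I | intermediate
21 | alkoxycarbonylpalladium chloride of 20 (C6–O–C(=O)–PdCl) | CC(C)(C)[Si](C)(C)OCCC[C@@]1(C)O[C@@H]1[C@@H](OC(=O)[Pd]Cl)C(=C=C)[C@@H](OC(=O)/C(C)=C/C)/C=C(/C)I | intermediate
22 | allylpalladium chloride of the closed lactone (Pd on C13, drawn as the σ form) | CC(C)(C)[Si](C)(C)OCCC[C@@]1(C)O[C@@H]1[C@H]1OC(=O)C(C[Pd]Cl)=C1[C@@H](OC(=O)/C(C)=C/C)/C=C(/C)I | intermediate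
23 | (5S)-3-(chloromethyl)-5-[(2R,3R)-3-[3-(tert-butyldimethylsilyloxy)propyl]-3-methyloxiran-2-yl]-4-[(1S,2Z)-3-iodo-1-[(E)-2-methylbut-2-enoyloxy]but-2-en-1-yl]furan-2(5H)-one | CC(C)(C)[Si](C)(C)OCCC[C@@]1(C)O[C@@H]1[C@H]1OC(=O)C(CCl)=C1[C@@H](OC(=O)/C(C)=C/C)/C=C(/C)I | intermediate
24 | (5S)-3-(acetoxymethyl)-5-[(2R,3R)-3-[3-(tert-butyldimethylsilyloxy)propyl]-3-methyloxiran-2-yl]-4-[(1S,2Z)-3-iodo-1-[(E)-2-methylbut-2-enoyloxy]but-2-en-1-yl]furan-2(5H)-one | CC(C)(C)[Si](C)(C)OCCC[C@@]1(C)O[C@@H]1[C@H]1OC(=O)C(COC(C)=O)=C1[C@@H](OC(=O)/C(C)=C/C)/C=C(/C)I | intermediate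
25 | (5S)-3-(acetoxymethyl)-5-[(2R,3R)-3-(3-hydroxypropyl)-3-methyloxiran-2-yl]-4-[(1S,2Z)-3-iodo-1-[(E)-2-methylbut-2-enoyloxy]but-2-en-1-yl]furan-2(5H)-one | OCCC[C@@]1(C)O[C@@H]1[C@H]1OC(=O)C(COC(C)=O)=C1[C@@H](OC(=O)/C(C)=C/C)/C=C(/C)I | intermediate
26 | (5S)-3-(acetoxymethyl)-4-[(1S,2Z)-3-iodo-1-[(E)-2-methylbut-2-enoyloxy]but-2-en-1-yl]-5-[(2R,3R)-3-methyl-3-(3-oxopropyl)oxiran-2-yl]furan-2(5H)-one | O=CCC[C@@]1(C)O[C@@H]1[C@H]1OC(=O)C(COC(C)=O)=C1[C@@H](OC(=O)/C(C)=C/C)/C=C(/C)I | intermediate
27 | alkenylchromium(III) dichloride from 26 (Cr on C10 in place of iodine) | O=CCC[C@@]1(C)O[C@@H]1[C@H]1OC(=O)C(COC(C)=O)=C1[C@@H](OC(=O)/C(C)=C/C)/C=C(/C)[Cr](Cl)Cl | intermediate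
28 | (1S,4R,5R,6S,8S,9Z)-13-acetoxy-4,5-epoxy-1-hydroxy-8-tigloyloxygermacra-7(11),9-dien-12,6-olide (CNP0222387.1) | C/C=C(\C)C(=O)O[C@H]1/C=C(/C)[C@@H](O)CC[C@@]2(C)O[C@@H]2[C@H]2OC(=O)C(COC(C)=O)=C12 | target

**Step count and risks**
Total step count: 19. Longest linear sequence: 15 steps (steps 5–11, then 12–19, from ethyl but-2-ynoate).

Steps most likely to fail:

1. Step 15 (key step). Transient Pd(0), released when the allyl–Pd bond of 22 is chlorinated, may insert into the alkenyl C–I bond before CuCl2 reoxidises it; acid-promoted opening of the oxirane is the second concern. Fallback (ring closure before carbonylation, so that no C–I bond is present): it sets out from 20 and comes back at 28. Buffered HF·pyridine should give the allene diol F1. Oxidation of the primary hydroxyl only (TEMPO, PhI(OAc)2) should give the hydroxy aldehyde F2. Ni/Cr ring closure under high dilution with minimal nickel should give the macrocyclic allenediol F3. The same PdCl2/CuCl2/CO/MgO carbonylation should then give the macrocyclic chloromethyl butenolide F4, and KOAc with 18-crown-6 should give 28.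

2. Step 19. The ring-closing transition state may show low facial selectivity at the C1 aldehyde (the A(1,3) argument is qualitative), so that the C1 epimer forms beside 28; oligomerisation competes if dilution is insufficient. Fallback (redox correction under reagent control): it sets out from 26 and comes back at 28. The ring closure is run as before, and the mixture of 28 and its C1 epimer F5 is oxidised with Dess–Martin periodinane to the macrocyclic C1 enone F6. Reduction with (R)-Me-CBS and catecholborane at low temperature should then deliver hydride to the face that gives the 1S alcohol 28.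

3. Step 13. The activated C6 oxygen may leave with SN2′ attack at the allene terminus C13, or with elimination, instead of clean inversion. Fallback (carbinol before oxirane, no inversion needed): it sets out from 4 and 16 and comes back at 20. MnO2 oxidation of 4 should give the enal F7. Indium coupling with 16 as in step 12 should give the dienyl allenol F8 together with its C6 epimer F9, which is removed by chromatography; no facial control at C6 is expected here. Hydroxyl-directed epoxidation of F8 with mCPBA should give the threo epoxy alcohol 20 directly, because A(1,3) strain from the C15 methyl holds H6 in the alkene plane and the peracid is delivered syn to the hydroxyl.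

**Further compounds**
F1 | step 15 | allene diol (20 without the silyl group; C1 and C6 hydroxyls free) | OCCC[C@@]1(C)O[C@@H]1[C@@H](O)C(=C=C)[C@@H](OC(=O)/C(C)=C/C)/C=C(/C)I
F2 | step 15 | hydroxy aldehyde (C1 aldehyde of F1, C6 hydroxyl free) | O=CCC[C@@]1(C)O[C@@H]1[C@@H](O)C(=C=C)[C@@H](OC(=O)/C(C)=C/C)/C=C(/C)I
F3 | step 15 | macrocyclic allenediol: (1S,4R,5R,6S,8S,9Z)-4,5-epoxy-1,6-dihydroxy-8-tigloyloxy ten-membered ring with exocyclic vinylidene on C7 | C/C=C(\C)C(=O)O[C@H]1/C=C(/C)[C@@H](O)CC[C@@]2(C)O[C@@H]2[C@@H](O)C1=C=C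
F4 | step 15 | macrocyclic chloromethyl butenolide (28 with Cl in place of OAc at C13) | C/C=C(\C)C(=O)O[C@H]1/C=C(/C)[C@@H](O)CC[C@@]2(C)O[C@@H]2[C@H]2OC(=O)C(CCl)=C12
F5 | step 19 | C1 epimer of 28 (1R) | C/C=C(\C)C(=O)O[C@H]1/C=C(/C)[C@H](O)CC[C@@]2(C)O[C@@H]2[C@H]2OC(=O)C(COC(C)=O)=C12
F6 | step 19 | macrocyclic C1 enone (1-oxo analogue of 28) | C/C=C(\C)C(=O)O[C@H]1/C=C(/C)C(=O)CC[C@@]2(C)O[C@@H]2[C@H]2OC(=O)C(COC(C)=O)=C12
F7 | step 13 | (E)-6-(tert-butyldimethylsilyloxy)-3-methylhex-2-enal | O=C/C=C(\C)CCCO[Si](C)(C)C(C)(C)C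
F8 | step 13 | (4R,5E)-9-(tert-butyldimethylsilyloxy)-3-[(1S,2Z)-3-iodo-1-[(E)-2-methylbut-2-enoyloxy]but-2-en-1-yl]-6-methylnona-1,2,5-trien-4-ol (same spatial sense at C6 as 20; descriptor R because C7 now outranks C5) | CC(C)(C)[Si](C)(C)OCCC/C(C)=C/[C@@H](O)C(=C=C)[C@@H](OC(=O)/C(C)=C/C)/C=C(/C)I
F9 | step 13 | (4S,5E)-9-(tert-butyldimethylsilyloxy)-3-[(1S,2Z)-3-iodo-1-[(E)-2-methylbut-2-enoyloxy]but-2-en-1-yl]-6-methylnona-1,2,5-trien-4-ol (C6 epimer of F8) | CC(C)(C)[Si](C)(C)OCCC/C(C)=C/[C@H](O)C(=C=C)[C@@H](OC(=O)/C(C)=C/C)/C=C(/C)I
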